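**Plan**

- Retrosynthesis: the aldehyde comes from a primary allylic alcohol and the two esters from acylations. That alcohol and the C3 hydroxyl come from reductive opening of a γ-lactone (temporary ring C) that ties the formyl carbon to the oxygen on C3.
- Ring B (the dihydrofuran) is then cut at O1–C2 and C3a–C3 together. This gives 4-hydroxyacetophenone (ring A with O1) and the methyl carbonate of the Morita–Baylis–Hillman adduct of tert-butyl acrylate and glyoxal dimethyl acetal.
- Enabling feature: C2 of ring B is the carbinol carbon of a Baylis–Hillman adduct (it carries O1 and the 1-formylvinyl carbon). Its neighbour C3 is at the aldehyde oxidation level. The cis relation of the C3 oxygen and the C2 vinyl group lets both sit in a cis-fused five-membered lactone.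
- Forward: Baylis–Hillman reaction, carbonate formation, then in one flask asymmetric allylic etherification (O1–C2), lactonisation (ring C) and Friedel–Crafts closure (C3a–C3, ring B). Then ketone reduction, lactone opening, acylations and a final oxidation.
- Stereochemistry: C2 from the chiral palladium ligand, C3 from the obligatory cis fusion of rings B and C, the side-chain carbinol from a CBS reduction, the Z alkene from angelic acid.

Key step: step 3

The ligand enantiomer that delivers the (R)-configured ether 6 is the one used; the sense of induction with this carbonate has to be determined by correlation on the first run.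

**Step 1**
Reactants: 1 tert-butyl acrylate; 2 2,2-dimethoxyacetaldehyde
Product: 3 tert-butyl 3-hydroxy-4,4-dimethoxy-2-methylidenebutanoate (racemic)
Conditions: DABCO (1 equiv), 1,4-dioxane/H2O, rt, 2–4 d
Reagents that add atoms: none
Why: Morita–Baylis–Hillman reaction, in which the amine-derived acrylate enolate adds to an electron-poor α,α-dialkoxy aldehyde; the new carbinol centre needs no control because it is erased in step 3.

**Step 2**
Reactants: 3 tert-butyl 3-hydroxy-4,4-dimethoxy-2-methylidenebutanoate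
Product: 4 tert-butyl 4,4-dimethoxy-3-[(methoxycarbonyl)oxy]-2-methylidenebutanoate (racemic)
Conditions: ClCO2Me, pyridine, DMAP (cat.), CH2Cl2, 0 °C → rt
Reagents that add atoms: methyl chloroformate, COC(=O)Cl
Why: O-acylation of the secondary allylic alcohol with a chloroformate should give the allylic carbonate, which serves as leaving group and as internal source of methoxide base in step 3.

**Step 3**
Reactants: 4 tert-butyl 4,4-dimethoxy-3-[(methoxycarbonyl)oxy]-2-methylidenebutanoate; 5 4-hydroxyacetophenone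
Product: 8 (3aR,8bR)-7-acetyl-3-methylidene-3a,8b-dihydrofuro[3,2-b][1]benzofuran-2(3H)-one, via allyl aryl ether 6 (not isolated), via methoxy lactone 7 (not isolated)
Conditions: Pd2(dba)3·CHCl3 (2.5 mol %), trans-DACH-phenyl bisphosphine ligand (7.5 mol %, enantiomer giving the (R)-ether), CH2Cl2, rt; then TMSOTf (4 equiv), −40 → 0 °C, same flask; aq. NaHCO3
Reagents that add atoms: none
Why: Proposed new method: zerovalent palladium ionises racemic 4 to a pair of interconverting π-allyl complexes, the phenoxide of 5 (generated by the released methoxide) attacks the substituted allyl terminus under ligand control to give branched ether 6, and TMSOTf then ionises the acetal so that the tert-butyl ester oxygen captures the oxocarbenium ion with loss of 2-methylpropene (pseudo-ester 7); a second ionisation gives a cyclic acyloxocarbenium ion that alkylates the ortho carbon of ring A. The closest known reaction types are the Tsuji–Trost-type dynamic kinetic asymmetric etherification of Morita–Baylis–Hillman carbonates with phenols, the acid-mediated cyclisation of aryloxyacetaldehyde acetals to benzofurans, and the Friedel–Crafts arylation of 5-hydroxy- and 5-alkoxy-furanones; their merger in one flask and the use of the lactone as a stereocontrolling ring on an acyl-substituted aryl ether are without precedent. Ring C closes by 5-exo-trig attack of the ester carbonyl oxygen on the C=O+ carbon, and ring B by 5-exo-trig Friedel–Crafts attack of the aromatic carbon on the acyloxocarbenium carbon. C2 is controlled by the chiral ligand; C3 is controlled by ring strain, because a trans-fused 5–5 system is prohibitively strained, so both acetal epimers of 7 converge on the cis-fused product and the acetal carbon needs no stereocontrol. The step needs branched over linear etherification (kinetic preference of this ligand class at room temperature), O- over C-allylation (acidic, para-substituted phenol) and ring closure faster than proton loss from C2 of the cation (low temperature, non-basic medium); the two ortho positions of 5 are equivalent, and the acetyl group para to O1 disfavours re-ionisation of the new benzylic C3–O bond, which protects the product from elimination to a benzofuran.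

**Step 4**
Reactants: 8 (3aR,8bR)-7-acetyl-3-methylidene-3a,8b-dihydrofuro[3,2-b][1]benzofuran-2(3H)-one
Product: 9 (3aR,8bR)-7-[(1R)-1-hydroxyethyl]-3-methylidene-3a,8b-dihydrofuro[3,2-b][1]benzofuran-2(3H)-one
Conditions: (S)-2-methyl-CBS-oxazaborolidine (20 mol %), catecholborane (1.8 equiv), toluene/CH2Cl2, −78 °C; MeOH, pH 7 buffer
Reagents that add atoms: none
Why: Corey–Bakshi–Shibata reduction, in which the (S)-catalyst should give the (R)-carbinol as it does with acetophenone (aryl as the large group), while catecholborane at low temperature leaves the lactone and its electron-poor alkene untouched.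

**Step 5**
Reactants: 9 (3aR,8bR)-7-[(1R)-1-hydroxyethyl]-3-methylidene-3a,8b-dihydrofuro[3,2-b][1]benzofuran-2(3H)-one
Product: 10 (3aR,8bR)-3-methylidene-7-[(1R)-1-(triethylsilyloxy)ethyl]-3a,8b-dihydrofuro[3,2-b][1]benzofuran-2(3H)-one
Conditions: Et3SiOTf, 2,6-lutidine, CH2Cl2, −78 °C
Reagents that add atoms: triethylsilyl trifluoromethanesulfonate, CC[Si](CC)(CC)OS(=O)(=O)C(F)(F)F
Why: standard silylation of a secondary alcohol, run with a non-nucleophilic base so that nothing adds to the α-methylene lactone.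

**Step 6**
Reactants: 10 (3aR,8bR)-3-methylidene-7-[(1R)-1-(triethylsilyloxy)ethyl]-3a,8b-dihydrofuro[3,2-b][1]benzofuran-2(3H)-one
Product: 11 (2R,3R)-2-(3-hydroxyprop-1-en-2-yl)-5-[(1R)-1-(triethylsilyloxy)ethyl]-2,3-dihydro-1-benzofuran-3-ol
Conditions: i-Bu2AlH (3.5 equiv), CH2Cl2, −78 → −20 °C; aq. potassium sodium tartrate
Reagents that add atoms: none
Why: 1,2-reduction of the α-methylene-γ-lactone through the lactol to the 2-methylene-1,4-diol removes temporary ring C; only the acyl C–O bond is cleaved, so C2 and C3 are untouched.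

**Step 7**
Reactants: 11 (2R,3R)-2-(3-hydroxyprop-1-en-2-yl)-5-[(1R)-1-(triethylsilyloxy)ethyl]-2,3-dihydro-1-benzofuran-3-ol
Product: 12 (2R,3R)-2-[3-(tert-butyldiphenylsilyloxy)prop-1-en-2-yl]-5-[(1R)-1-(triethylsilyloxy)ethyl]-2,3-dihydro-1-benzofuran-3-ol
Conditions: t-BuPh2SiCl (1.05 equiv), imidazole, CH2Cl2, 0 °C
Reagents that add atoms: tert-butyl(chloro)diphenylsilane, CC(C)(C)[Si](Cl)(c1ccccc1)c1ccccc1
Why: the bulky silyl chloride should react at the primary allylic hydroxyl and leave the hindered secondary benzylic hydroxyl at C3 free (steric differentiation in silylation).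

**Step 8**
Reactants: 12 (2R,3R)-2-[3-(tert-butyldiphenylsilyloxy)prop-1-en-2-yl]-5-[(1R)-1-(triethylsilyloxy)ethyl]-2,3-dihydro-1-benzofuran-3-ol
Product: 13 (2R,3R)-2-[3-(tert-butyldiphenylsilyloxy)prop-1-en-2-yl]-5-[(1R)-1-(triethylsilyloxy)ethyl]-2,3-dihydro-1-benzofuran-3-yl acetate
Conditions: Ac2O, pyridine, DMAP (cat.), CH2Cl2, 0 °C → rt
Reagents that add atoms: acetic anhydride, CC(=O)OC(C)=O
Why: DMAP-catalysed acetylation of the only free hydroxyl installs the C3 acetate with retention, since the C3–O bond is not broken.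

**Step 9**
Reactants: 13 (2R,3R)-2-[3-(tert-butyldiphenylsilyloxy)prop-1-en-2-yl]-5-[(1R)-1-(triethylsilyloxy)ethyl]-2,3-dihydro-1-benzofuran-3-yl acetate
Product: 14 (2R,3R)-2-[3-(tert-butyldiphenylsilyloxy)prop-1-en-2-yl]-5-[(1R)-1-hydroxyethyl]-2,3-dihydro-1-benzofuran-3-yl acetate
Conditions: HF·pyridine, pyridine, THF, 0 °C
Reagents that add atoms: none
Why: buffered HF·pyridine should cleave the triethylsilyl ether much faster than the tert-butyldiphenylsilyl ether (selective desilylation), and the nearly neutral medium spares the acid-sensitive benzylic positions.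

**Step 10**
Reactants: 14 (2R,3R)-2-[3-(tert-butyldiphenylsilyloxy)prop-1-en-2-yl]-5-[(1R)-1-hydroxyethyl]-2,3-dihydro-1-benzofuran-3-yl acetate; 15 angelic acid
Product: 17 (1R)-1-{(2R,3R)-3-acetoxy-2-[3-(tert-butyldiphenylsilyloxy)prop-1-en-2-yl]-2,3-dihydro-1-benzofuran-5-yl}ethyl (2Z)-2-methylbut-2-enoate, via angelic 2,4,6-trichlorobenzoic anhydride 16 (not isolated)
Conditions: 15, 2,4,6-trichlorobenzoyl chloride, Et3N, toluene, rt; then 14, toluene, 75 °C, no DMAP
Reagents that add atoms: none
Why: Yamaguchi esterification, in which the alcohol attacks the less hindered angeloyl carbonyl of the mixed anhydride with retention at the carbinol carbon; leaving out DMAP should avoid isomerisation of the Z alkene.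

**Step 11**
Reactants: 17 (1R)-1-{(2R,3R)-3-acetoxy-2-[3-(tert-butyldiphenylsilyloxy)prop-1-en-2-yl]-2,3-dihydro-1-benzofuran-5-yl}ethyl (2Z)-2-methylbut-2-enoate
Product: 18 (1R)-1-[(2R,3R)-3-acetoxy-2-(3-hydroxyprop-1-en-2-yl)-2,3-dihydro-1-benzofuran-5-yl]ethyl (2Z)-2-methylbut-2-enoate
Conditions: Bu4NF, AcOH (1 equiv per fluoride), THF, 0 °C → rt
Reagents that add atoms: none
Why: fluoride-mediated cleavage of the primary silyl ether, buffered with acetic acid so that the two esters and the base-sensitive C2–H/C3–OAc pair should survive.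

**Step 12**
Reactants: 18 (1R)-1-[(2R,3R)-3-acetoxy-2-(3-hydroxyprop-1-en-2-yl)-2,3-dihydro-1-benzofuran-5-yl]ethyl (2Z)-2-methylbut-2-enoate
Product: 19 (1R)-1-[(2R,3R)-3-acetoxy-2-(3-oxoprop-1-en-2-yl)-2,3-dihydro-1-benzofuran-5-yl]ethyl (2Z)-2-methylbut-2-enoate (CNP0294391.3)
Conditions: Dess–Martin periodinane, NaHCO3, CH2Cl2, 0 °C → rt
Reagents that add atoms: none
Why: Dess–Martin oxidation of the primary allylic alcohol under buffered, neutral conditions should give the 2-substituted acrolein last, so that this base- and nucleophile-sensitive group sees no further reagent.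

**Compound list**

1 | tert-butyl acrylate | C=CC(=O)OC(C)(C)C | starting material
2 | 2,2-dimethoxyacetaldehyde (glyoxal dimethyl acetal, sold as aqueous solution) | COC(OC)C=O | starting material
3 | tert-butyl 3-hydroxy-4,4-dimethoxy-2-methylidenebutanoate (racemic) | C=C(C(O)C(OC)OC)C(=O)OC(C)(C)C | intermediate
4 | tert-butyl 4,4-dimethoxy-3-[(methoxycarbonyl)oxy]-2-methylidenebutanoate (racemic) | C=C(C(OC(=O)OC)C(OC)OC)C(=O)OC(C)(C)C | intermediate
5 | 4-hydroxyacetophenone | CC(=O)c1ccc(O)cc1 | starting material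
6 | tert-butyl (3R)-3-(4-acetylphenoxy)-4,4-dimethoxy-2-methylidenebutanoate (allyl aryl ether, formed in the flask) | C=C(C(=O)OC(C)(C)C)[C@@H](Oc1ccc(C(C)=O)cc1)C(OC)OC | intermediate
7 | (4R)-4-(4-acetylphenoxy)-5-methoxy-3-methylideneoxolan-2-one (methoxy lactone, both acetal epimers, formed in the flask) | C=C1C(=O)OC(OC)[C@@H]1Oc1ccc(C(C)=O)cc1 | intermediate
8 | (3aR,8bR)-7-acetyl-3-methylidene-3a,8b-dihydrofuro[3,2-b][1]benzofuran-2(3H)-one (cis-fused tricyclic α-methylene lactone) | C=C1[C@H]2Oc3ccc(C(C)=O)cc3[C@H]2OC1=O | intermediate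
9 | (3aR,8bR)-7-[(1R)-1-hydroxyethyl]-3-methylidene-3a,8b-dihydrofuro[3,2-b][1]benzofuran-2(3H)-one | C=C1[C@H]2Oc3ccc([C@@H](C)O)cc3[C@H]2OC1=O | intermediate
10 | (3aR,8bR)-3-methylidene-7-[(1R)-1-(triethylsilyloxy)ethyl]-3a,8b-dihydrofuro[3,2-b][1]benzofuran-2(3H)-one | C=C1[C@H]2Oc3ccc([C@@H](C)O[Si](CC)(CC)CC)cc3[C@H]2OC1=O | intermediate
11 | (2R,3R)-2-(3-hydroxyprop-1-en-2-yl)-5-[(1R)-1-(triethylsilyloxy)ethyl]-2,3-dihydro-1-benzofuran-3-ol | C=C(CO)[C@H]1Oc2ccc([C@@H](C)O[Si](CC)(CC)CC)cc2[C@H]1O | intermediate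
12 | (2R,3R)-2-[3-(tert-butyldiphenylsilyloxy)prop-1-en-2-yl]-5-[(1R)-1-(triethylsilyloxy)ethyl]-2,3-dihydro-1-benzofuran-3-ol | C=C(CO[Si](c1ccccc1)(c1ccccc1)C(C)(C)C)[C@H]1Oc2ccc([C@@H](C)O[Si](CC)(CC)CC)cc2[C@H]1O | intermediate
13 | (2R,3R)-2-[3-(tert-butyldiphenylsilyloxy)prop-1-en-2-yl]-5-[(1R)-1-(triethylsilyloxy)ethyl]-2,3-dihydro-1-benzofuran-3-yl acetate | C=C(CO[Si](c1ccccc1)(c1ccccc1)C(C)(C)C)[C@H]1Oc2ccc([C@@H](C)O[Si](CC)(CC)CC)cc2[C@H]1OC(C)=O | intermediate
14 | (2R,3R)-2-[3-(tert-butyldiphenylsilyloxy)prop-1-en-2-yl]-5-[(1R)-1-hydroxyethyl]-2,3-dihydro-1-benzofuran-3-yl acetate | C=C(CO[Si](c1ccccc1)(c1ccccc1)C(C)(C)C)[C@H]1Oc2ccc([C@@H](C)O)cc2[C@H]1OC(C)=O | intermediate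
15 | angelic acid, (2Z)-2-methylbut-2-enoic acid | C/C=C(/C)C(=O)O | starting material
16 | angelic 2,4,6-trichlorobenzoic anhydride (mixed anhydride, formed in the flask) | C/C=C(/C)C(=O)OC(=O)c1c(Cl)cc(Cl)cc1Cl | intermediate
17 | (1R)-1-{(2R,3R)-3-acetoxy-2-[3-(tert-butyldiphenylsilyloxy)prop-1-en-2-yl]-2,3-dihydro-1-benzofuran-5-yl}ethyl (2Z)-2-methylbut-2-enoate | C=C(CO[Si](c1ccccc1)(c1ccccc1)C(C)(C)C)[C@H]1Oc2ccc([C@@H](C)OC(=O)/C(C)=C\C)cc2[C@H]1OC(C)=O | intermediate
18 | (1R)-1-[(2R,3R)-3-acetoxy-2-(3-hydroxyprop-1-en-2-yl)-2,3-dihydro-1-benzofuran-5-yl]ethyl (2Z)-2-methylbut-2-enoate | C=C(CO)[C@H]1Oc2ccc([C@@H](C)OC(=O)/C(C)=C\C)cc2[C@H]1OC(C)=O | intermediate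
19 | (1R)-1-[(2R,3R)-3-acetoxy-2-(3-oxoprop-1-en-2-yl)-2,3-dihydro-1-benzofuran-5-yl]ethyl (2Z)-2-methylbut-2-enoate (CNP0294391.3) | C=C(C=O)[C@H]1Oc2ccc([C@@H](C)OC(=O)/C(C)=C\C)cc2[C@H]1OC(C)=O | target

**Step count and risks**

Total step count: 12. Longest linear sequence: 12 steps (from 1 and 2 to 19); 5 and 15 enter at steps 3 and 10.

Steps most likely to fail:

1. Step 3 (proposed new method). Ring closure onto the acetyl-deactivated ring A may be too slow, so that the acyloxocarbenium ion loses the proton at C2 and the stereocentre is erased; the etherification may also turn toward the linear regioisomer. The fallback makes the same two bonds in separate, precedented steps, sets out from 4 and comes back at 8. The same palladium-catalysed asymmetric etherification of 4, now with commercial 4-hydroxy-3-iodoacetophenone, should give tert-butyl (3R)-3-(4-acetyl-2-iodophenoxy)-4,4-dimethoxy-2-methylidenebutanoate F1. Selective acetal hydrolysis (Amberlyst-15, wet acetone, rt) should give the aldehyde tert-butyl (3R)-3-(4-acetyl-2-iodophenoxy)-2-methylidene-4-oxobutanoate F2, used crude. An intramolecular Nozaki–Hiyama–Kishi reaction (CrCl2 in excess, NiCl2 cat., DMF, rt; divalent chromium tolerates the ketone and the ester) should close ring B to tert-butyl 2-[(2R,3R)-5-acetyl-3-hydroxy-2,3-dihydro-1-benzofuran-2-yl]prop-2-enoate F3 together with its trans isomer. TFA in CH2Cl2 then removes the tert-butyl group and lactonises only the cis isomer to 8; the trans hydroxy acid cannot lactonise and is separated.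

2. Step 10. The angeloyl group may isomerise to the E-configured tigloyl group during activation or heating, or the benzylic carbinol may eliminate. The fallback builds the Z alkene on the ester instead of carrying it in, sets out from 14 and comes back at 17. Coupling of 14 with 2-[bis(2,2,2-trifluoroethoxy)phosphoryl]propanoic acid (EDC·HCl, DMAP cat., CH2Cl2, 0 °C) should give (1R)-1-{(2R,3R)-3-acetoxy-2-[3-(tert-butyldiphenylsilyloxy)prop-1-en-2-yl]-2,3-dihydro-1-benzofuran-5-yl}ethyl 2-[bis(2,2,2-trifluoroethoxy)phosphoryl]propanoate F4. A Still–Gennari olefination (KN(SiMe3)2, 18-crown-6, THF, −78 °C, then acetaldehyde) should then give the Z-configured 2-methylbut-2-enoate 17; the phosphonate is deprotonated first because it is far more acidic than the acetate.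

3. Step 11. Cleavage of the hindered silyl ether under buffered fluoride may be slow, and prolonged exposure can lead to loss of the C3 acetate by elimination toward the aromatic benzofuran or to ester cleavage. The fallback replaces silyl protection of the primary hydroxyl by enzymatic differentiation of esters, sets out from 11 and comes back at 18. Acetylation of both hydroxyls of 11 (Ac2O, pyridine, DMAP cat.) should give (2R,3R)-2-(3-acetoxyprop-1-en-2-yl)-5-[(1R)-1-(triethylsilyloxy)ethyl]-2,3-dihydro-1-benzofuran-3-yl acetate F5. Buffered HF·pyridine should give (2R,3R)-2-(3-acetoxyprop-1-en-2-yl)-5-[(1R)-1-hydroxyethyl]-2,3-dihydro-1-benzofuran-3-yl acetate F6. Yamaguchi esterification with 15 through 16, as in step 10, should give (1R)-1-[(2R,3R)-3-acetoxy-2-(3-acetoxyprop-1-en-2-yl)-2,3-dihydro-1-benzofuran-5-yl]ethyl (2Z)-2-methylbut-2-enoate F7. Candida antarctica lipase B in pH 7 phosphate buffer/MTBE should then hydrolyse only the unhindered primary allylic acetate and leave the hindered secondary benzylic acetate and the angelate, giving 18.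

**Further compounds**

F1 | step 3 | tert-butyl (3R)-3-(4-acetyl-2-iodophenoxy)-4,4-dimethoxy-2-methylidenebutanoate | C=C(C(=O)OC(C)(C)C)[C@@H](Oc1ccc(C(C)=O)cc1I)C(OC)OC
F2 | step 3 | tert-butyl (3R)-3-(4-acetyl-2-iodophenoxy)-2-methylidene-4-oxobutanoate | C=C(C(=O)OC(C)(C)C)[C@@H](Oc1ccc(C(C)=O)cc1I)C=O
F3 | step 3 | tert-butyl 2-[(2R,3R)-5-acetyl-3-hydroxy-2,3-dihydro-1-benzofuran-2-yl]prop-2-enoate | C=C(C(=O)OC(C)(C)C)[C@H]1Oc2ccc(C(C)=O)cc2[C@H]1O
F4 | step 10 | (1R)-1-{(2R,3R)-3-acetoxy-2-[3-(tert-butyldiphenylsilyloxy)prop-1-en-2-yl]-2,3-dihydro-1-benzofuran-5-yl}ethyl 2-[bis(2,2,2-trifluoroethoxy)phosphoryl]propanoate | C=C(CO[Si](c1ccccc1)(c1ccccc1)C(C)(C)C)[C@H]1Oc2ccc([C@@H](C)OC(=O)C(C)P(=O)(OCC(F)(F)F)OCC(F)(F)F)cc2[C@H]1OC(C)=O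
F5 | step 11 | (2R,3R)-2-(3-acetoxyprop-1-en-2-yl)-5-[(1R)-1-(triethylsilyloxy)ethyl]-2,3-dihydro-1-benzofuran-3-yl acetate | C=C(COC(C)=O)[C@H]1Oc2ccc([C@@H](C)O[Si](CC)(CC)CC)cc2[C@H]1OC(C)=O
F6 | step 11 | (2R,3R)-2-(3-acetoxyprop-1-en-2-yl)-5-[(1R)-1-hydroxyethyl]-2,3-dihydro-1-benzofuran-3-yl acetate | C=C(COC(C)=O)[C@H]1Oc2ccc([C@@H](C)O)cc2[C@H]1OC(C)=O
F7 | step 11 | (1R)-1-[(2R,3R)-3-acetoxy-2-(3-acetoxyprop-1-en-2-yl)-2,3-dihydro-1-benzofuran-5-yl]ethyl (2Z)-2-methylbut-2-enoate | C=C(COC(C)=O)[C@H]1Oc2ccc([C@@H](C)OC(=O)/C(C)=C\C)cc2[C@H]1OC(C)=O
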